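## Structural features

Lespeflorin A3 is a (2S)-flavanone in which benzene ring A is fused to the dihydropyranone ring C (O1, C2, C3 and the C4 carbonyl), and C2 carries ring B, the benzene ring of a 2,2-dimethyl-2H-chromene attached through its C6. C2 is the only stereocentre, so it has no stereochemical neighbour, but it is benzylic, bears the ring oxygen and lies beta to the C4 ketone, and base can therefore scramble it through retro-oxa-Michael opening of ring C to the 2'-hydroxychalcone. Ring A is pentasubstituted: C4a carries the acyl carbon, C8a the ring oxygen, C7 a free hydroxyl, C6 and C8 each a 3-methylbut-2-enyl (prenyl) group, and only C5 carries hydrogen. The fragile groups are the two prenyl chains ortho to the C7 hydroxyl, which acids, halonium sources, quinone oxidants and divalent palladium can cyclise onto the phenol, together with the cis-disubstituted double bond of the chromene and the electron-rich resorcinol core. The real difficulty is the contiguous prenyl–hydroxyl–prenyl array on C6, C7 and C8, which electrophilic prenylation of an arene delivers with poor regiocontrol, together with enantiocontrol at the labile C2. The key step exploits the fact that C7 with C6, C8 and their prenyl groups maps onto a symmetric ketone (C7 as the carbonyl carbon, C6 and C8 as its alpha carbons), while C5, C4a and C8a map onto the beta carbon, alpha carbon and carbonyl carbon of an acrylate. Ring A can therefore be built at the cyclohexane-1,3-dione oxidation level, where the two ring oxygens already stand in the 1,3-relationship of the resorcinol.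

## Logic of the disconnections

21 to 20: only the O–Si bond at C7 is cut. The C7 hydroxyl is acidic (para to the carbonyl), would stop the conjugate addition as its phenoxide, and is the group onto which either prenyl chain can cyclise, so it stays masked until the end. The forward step must cleave the silyl ether without being basic enough to open ring C or acidic enough to touch the prenyl groups.

20 to 15 and 19: the C2–C1' bond between ring C and ring B is cut. This places the creation of the single stereocentre in one catalyst-controlled step near the end and splits the molecule into two achiral halves; 15 is flat and 19 carries all of ring B. The forward step needs enantioface-selective 1,4-addition to a weakly electrophilic C2=C3 bond, without ring opening of the metal enolate and without touching three other alkenes.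

19 to 18, then to 16 and 17: first the C–B bond is cut, then the O1–C2 and C4–C4a bonds of the pyran ring of the chromene (numbering of the chromene itself). This reduces ring B to a simple para-substituted phenol and a five-carbon enal. The forward condensation must be ortho-selective; the para bromine blocks the only competing position and later becomes the boron handle.

15 to 13, by way of 14: the O1–C2 bond is cut and C4 is taken down to the alcohol level. Ring C is then closed by addition of the C8a hydroxyl to an ynone, which needs no acid. The forward step needs an oxidation that tolerates a free phenol and a 6-endo instead of a 5-exo ring closure.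

13 to 12: the C3–C4 bond is cut, so that C2 and C3 arrive together as an acetylide. The demand is clean 1,2-addition to an aldehyde next to a free phenol and in the presence of an aryl silyl ether.

12 to 11: the O–Si bond is cut. The forward silylation must choose the C7 hydroxyl (position 4 of 11) over the hydroxyl that becomes O1; the hydrogen bond of the latter to the aldehyde secures this.

11 to 10: the C4a–C4 bond is cut. C4a is the only ring carbon ortho to an unhindered hydroxyl, so a chelation-directed formylation can only go there. This replaces an acid-mediated C-acetylation, which would expose two ortho-prenyl phenols to a Lewis acid. The gain is a carbonyl-free resorcinol; the demand is strict ortho delivery under non-acidic conditions.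

10 to 7, by way of 9 and 8: no skeletal bond is cut; two hydrogens are returned to C4a and C5. This brings ring A to the dione level, where it can be built by carbonyl chemistry. The forward dehydrogenation must spare the prenyl groups, and the site of enolisation is immaterial because every enol regioisomer leads to the same arene.

7 to 5 and 6: the C6–C5 and C8–C8a bonds are cut. Ring A falls apart into a symmetric ketone and a three-carbon acrylate unit, and the prenyl–oxygen–prenyl array becomes a matter of connectivity alone. The forward step needs one Michael addition followed by ring closure, not a second Michael addition.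

5 to 4, then by way of 3 to 1 and 2: the two ester groups are restored, then the two bonds from the future C6 and C8 to the prenyl CH2 groups are cut one after the other. The ester groups make both alkylations easy and are removed under neutral conditions. The demand is alkylation on both sides of the ketone and not twice on one side.

## Other disconnections considered

Alternative 1: The cut is the C4a–C5 bond of ring A, with the ring unfolded into a 4-pyranone. The precursor is 2-[(3E)-4-(2,2-dimethyl-2H-chromen-6-yl)-2-oxobut-3-en-1-yl]-3,5-bis(3-methylbut-2-en-1-yl)-4H-pyran-4-one A2. In the forward key step an alkoxide adds to the unsubstituted ring carbon of A2, the pyranone opens, and the side-chain methylene carbanion condenses on that same carbon. Expulsion of the alkoxide and tautomerisation then give the chalcone (2E)-1-[2,4-dihydroxy-3,5-bis(3-methylbut-2-en-1-yl)phenyl]-3-(2,2-dimethyl-2H-chromen-6-yl)prop-2-en-1-one A1.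
- In its favour: in A1 ring A is born aromatic with the acyl carbon, both prenyl groups and the whole C2–C3–ring B chain already attached. No dehydrogenation, no formylation and no separate C2–aryl bond formation are needed; on these points it is better than the chosen plan, which spends steps 4, 5, 7 and 8 on them.
- Against it: A2 is a fully substituted pyranone with a sensitive beta-keto enone side chain and must itself be built in several steps. The alkoxide can also add to the cinnamoyl double bond of A2. Because A1 is a chalcone, C2 would have to be set by an asymmetric oxa-Michael closure of an unactivated 2'-hydroxychalcone. That is a less dependable way of controlling C2 than the conjugate arylation of 15, and the basic medium of the key step would equilibrate any flavanone formed from A1.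
- Comparison: regiochemistry of ring A is fixed by connectivity in both plans (equal). The route through A1 wins on bonds formed per step; the chosen plan wins on access to its precursor (5 is two steps from bulk chemicals, A2 is not) and on the stereocentre.

Alternative 2: The cut is the O1–C8a bond. The precursor is (1S,3S)-1-[2-bromo-4-(tert-butyldimethylsilyloxy)-3,5-bis(3-methylbut-2-en-1-yl)phenyl]-3-(2,2-dimethyl-2H-chromen-6-yl)propane-1,3-diol A4. Under CuI, a phenanthroline-type ligand and Cs2CO3, the hydroxyl of A4 on the carbon that bears ring B would displace the bromide. The product would be (2S,4S)-7-(tert-butyldimethylsilyloxy)-2-(2,2-dimethyl-2H-chromen-6-yl)-6,8-bis(3-methylbut-2-en-1-yl)chroman-4-ol A3. Oxidation of A3 at C4 and desilylation would follow.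
- In its favour: the C2–O bond of A4 is never broken, so the configuration set earlier by reagent control is carried into A3 with retention, and no enolisable flavanone exists until the final oxidation. On security of C2 this plan is better than the chosen one, whose step 11 depends on the face selectivity of a catalyst. The other hydroxyl of A4 cannot compete, since it could only close a four-membered ring.
- Against it: ring A of A4 must be a hexasubstituted bromoarene, which makes the central problem of the target harder, since a bromine has to be placed next to a prenyl group on an electron-rich ring. Copper-mediated etherification of a di-ortho-substituted bromide by a secondary benzylic alkoxide should be slow, and the hot basic medium threatens the aryl silyl ether. Two carbinol centres are made for A4 and one is then oxidised away.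
- Comparison: a cheap base-metal catalyst in place of a rhodium complex (better), stereochemistry more secure (better), but clearly more steps to A4 and no solution for ring A (worse).

Alternative 3: The cuts are C7–C8, C4a–C8a and C6–C7. The dienyl diazoketone (3E)-1-diazo-7-methylocta-3,6-dien-2-one A6 would undergo photochemical Wolff rearrangement to a vinylketene. This would add to the siloxyalkyne triisopropyl[(5-methylhex-4-en-1-yn-1-yl)oxy]silane A7 by [2+2] cycloaddition, four-electron ring opening and six-electron closure (Danheiser benzannulation). The product would be 2,6-bis(3-methylbut-2-en-1-yl)-3-(triisopropylsilyloxy)phenol A5.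
- In its favour: A5 arises by a convergent, regiospecific assembly under neutral conditions, with the ring formed already aromatic. No dehydrogenation has to be carried out beside prenyl groups, which is better than step 4 of the chosen plan. The two oxygens of A5 emerge differentiated, a feature the chosen plan only reaches in step 6.
- Against it: the differentiation in A5 is the wrong way round for what follows. The C7 hydroxyl is free and the oxygen destined to be O1 is silylated, so a protecting-group exchange is needed before C4a can be functionalised through its ortho hydroxyl. A6 has a skipped diene whose doubly activated CH2 invites isomerisation into conjugation, and it must be made with diazo chemistry; A7 needs an ynolate or alkynyl ether preparation.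
- Comparison: both plans avoid electrophilic prenylation (equal), and both still have to attach C4 to C4a afterwards (equal). The benzannulation to A5 is mechanistically more elegant, but the chosen plan reaches 10 in four steps from commodity materials with ordinary enolate chemistry and is ahead on step economy and handling.

Key step: step 3

Remark on stereochemistry: the sense of induction in step 11 is assigned by analogy with aryl–rhodium additions to cyclohex-2-enone under (S)-configured biaryl bisphosphines, the chromone being taken to bind through the same enone face; should it bind through the other face, the (R)-ligand would be used.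

Remark on tautomers: 7 is written as the diketone but is handled as a mixture of enol tautomers and C4 epimers, all of which lead to the same arene.

## Route

Step 1
Reactants: 1 dimethyl 3-oxopentanedioate (dimethyl 1,3-acetonedicarboxylate); 2 1-bromo-3-methylbut-2-ene (prenyl bromide)
Product: 4 dimethyl 2,4-bis(3-methylbut-2-en-1-yl)-3-oxopentanedioate, via mono-prenyl keto diester 3 (not isolated)
Conditions: NaH (1.05 equiv), THF, 0 °C; 2 (1.0 equiv), rt; then NaH (1.05 equiv), 0 °C; 2 (1.05 equiv), rt
Reagents that add atoms: 1-bromo-3-methylbut-2-ene (second equivalent of 2), CC(C)=CCBr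
Why: Stepwise C-alkylation of a beta-keto diester enolate; in the mono-prenyl compound 3 the untouched CH2 is the more acidic and less hindered site, so the second enolate forms and is alkylated on the other side of the ketone. Product 4 should form as a mixture of diastereomers and enol forms, which is of no consequence because both centres lose their ester group in step 2.

Step 2
Reactants: 4 dimethyl 2,4-bis(3-methylbut-2-en-1-yl)-3-oxopentanedioate
Product: 5 2,10-dimethylundeca-2,9-dien-6-one
Conditions: LiCl (2.5 equiv), H2O (4 equiv), DMSO, 150 °C
Reagents that add atoms: none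
Why: Krapcho dealkoxycarbonylation; chloride demethylates each beta-keto ester and the beta-keto carboxylates lose CO2 under neutral conditions that leave the trisubstituted alkenes untouched.

Step 3
Reactants: 5 2,10-dimethylundeca-2,9-dien-6-one; 6 methyl acrylate
Product: 7 2,4-bis(3-methylbut-2-en-1-yl)cyclohexane-1,3-dione
Conditions: KOtBu (1.5 equiv), THF, 0 °C; 6 (1.1 equiv) added over 2 h; rt; then 1 M HCl to pH 3, 0 °C
Reagents that add atoms: none
Why: KOtBu converts 5 into its potassium enolate, which adds to 6 in a Michael reaction and so forms C6–C5; proton transfer then moves the negative charge to the other alpha carbon of the ketone, which attacks the ester carbonyl, forms C8–C8a and expels methoxide (intramolecular Claisen condensation). The closest known reaction type is the base-mediated consecutive Michael–Claisen annulation of dialkyl ketones with acrylates to cyclohexane-1,3-diones. Ring A closes in a 6-(enolendo)-exo-trig mode, the favoured mode for a ketone enolate attacking an ester five atoms away. No lasting stereocentre is made: C2 and C4 of 7 are epimerisable carbons of an enolised dione and both become aromatic in step 4. The selectivity that matters is one Michael addition followed by ring closure instead of a second Michael addition; slow addition keeps the concentration of 6 low, the ring closure is intramolecular, and deprotonation of the acidic 1,3-dione by the liberated alkoxide removes the product from every equilibrium. Because 5 is symmetric, either alpha carbon can begin and the same dione results, so the prenyl–oxygen–prenyl array of C6–C7–C8 is fixed by connectivity and not by arene substitution. The trisubstituted alkenes are inert to alkoxide, and the cold dilute acid quench is too short to cyclise the 2-prenyl enol.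

Step 4
Reactants: 7 2,4-bis(3-methylbut-2-en-1-yl)cyclohexane-1,3-dione
Product: 10 2,4-bis(3-methylbut-2-en-1-yl)benzene-1,3-diol, via bis(trimethylsilyl) dienol ether 8 (not isolated), via mono(trimethylsilyl) resorcinol ether 9 (not isolated)
Conditions: TMSOTf (2.4 equiv), Et3N (3 equiv), CH2Cl2, 0 °C; then Pd(OAc)2 (1.1 equiv), MeCN, rt; then MeOH, citric acid (cat.), rt
Reagents that add atoms: trimethylsilyl trifluoromethanesulfonate, C[Si](C)(C)OS(=O)(=O)C(F)(F)F (its silyl groups sit in 8 and 9 only and are gone in 10)
Why: Saegusa–Ito oxidation; soft enolisation gives the bis(silyl) dienol ether, Pd(OAc)2 palladates its terminal carbon, and beta-hydride elimination gives a cyclohexadienone that tautomerises to the phenol, both possible dienol ether regioisomers converging on 10 once the remaining silyl group is methanolysed. Stoichiometric divalent palladium at room temperature without a reoxidant is chosen so that no turnover is available for Wacker-type cyclisation of the ortho-prenyl phenol.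

Step 5
Reactants: 10 2,4-bis(3-methylbut-2-en-1-yl)benzene-1,3-diol
Product: 11 2,4-dihydroxy-3,5-bis(3-methylbut-2-en-1-yl)benzaldehyde
Conditions: MgCl2 (3 equiv), Et3N (6 equiv), (CH2O)n (6 equiv), MeCN, 80 °C; then cold 5% aq. citric acid
Reagents that add atoms: paraformaldehyde (as formaldehyde, C=O)
Why: Magnesium-mediated ortho-formylation (Casnati–Skattebøl reaction); the magnesium phenoxide delivers formaldehyde to the ortho carbon through a chelate and a second formaldehyde oxidises the benzylic alkoxide by hydride transfer. Only one hydroxyl of 10 has a free ortho position, so only C4a can react, and the amine-buffered medium spares the prenyl groups that an acid-mediated C-acetylation would endanger.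

Step 6
Reactants: 11 2,4-dihydroxy-3,5-bis(3-methylbut-2-en-1-yl)benzaldehyde
Product: 12 4-(tert-butyldimethylsilyloxy)-2-hydroxy-3,5-bis(3-methylbut-2-en-1-yl)benzaldehyde
Conditions: TBSCl (1.2 equiv), imidazole (2.5 equiv), DMF, 0 °C to rt
Reagents that add atoms: tert-butyldimethylsilyl chloride, CC(C)(C)[Si](C)(C)Cl
Why: Selective phenol silylation; the 2-hydroxyl is held in a hydrogen bond to the aldehyde, so the more acidic 4-hydroxyl para to the formyl group should be silylated in spite of its two ortho substituents.

Step 7
Reactants: 12 4-(tert-butyldimethylsilyloxy)-2-hydroxy-3,5-bis(3-methylbut-2-en-1-yl)benzaldehyde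
Product: 13 1-[4-(tert-butyldimethylsilyloxy)-2-hydroxy-3,5-bis(3-methylbut-2-en-1-yl)phenyl]prop-2-yn-1-ol (racemic)
Conditions: ethynylmagnesium bromide (2.5 equiv), THF, −20 to 0 °C; aq. NH4Cl
Reagents that add atoms: ethynylmagnesium bromide, C#C[Mg]Br
Why: Grignard addition to an aldehyde; the first equivalent deprotonates the phenol and the second adds to the chelated salicylaldehyde, bringing in C3 and C2. The new carbinol centre is racemic and is erased in step 8.

Step 8
Reactants: 13 1-[4-(tert-butyldimethylsilyloxy)-2-hydroxy-3,5-bis(3-methylbut-2-en-1-yl)phenyl]prop-2-yn-1-ol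
Product: 15 7-(tert-butyldimethylsilyloxy)-6,8-bis(3-methylbut-2-en-1-yl)-4H-chromen-4-one, via hydroxyaryl ynone 14 (not isolated)
Conditions: MnO2 (15 equiv), CH2Cl2, rt; filter; DMAP (10 mol%), CH2Cl2, rt
Reagents that add atoms: none
Why: MnO2 oxidation of a benzylic–propargylic alcohol, then amine-catalysed 6-endo-dig oxa-Michael cyclisation of the ortho-hydroxyaryl ynone; the phenol adds to the unsubstituted beta carbon, the electronically favoured position, so the chromone and not a five-membered ring should form, and no acid is involved.

Step 9
Reactants: 16 4-bromophenol; 17 3-methylbut-2-enal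
Product: 18 6-bromo-2,2-dimethyl-2H-chromene
Conditions: PhB(OH)2 (1.0 equiv), AcOH, toluene, reflux with azeotropic removal of water
Reagents that add atoms: none
Why: Phenylboronic acid-templated ortho-condensation of a phenol with an enal; the aryl boronate directs attack on the aldehyde to the ortho carbon, thermal loss of the boron unit gives an ortho-quinone methide, and oxa-six-electron electrocyclisation closes the 2,2-dimethylpyran ring. The para bromine blocks the only other reactive position.

Step 10
Reactants: 18 6-bromo-2,2-dimethyl-2H-chromene
Product: 19 (2,2-dimethyl-2H-chromen-6-yl)boronic acid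
Conditions: n-BuLi (1.1 equiv), THF, −78 °C; B(OiPr)3 (1.5 equiv), −78 °C to rt; then 1 M HCl, 0 °C
Reagents that add atoms: triisopropyl borate, CC(C)OB(OC(C)C)OC(C)C; water, O
Why: Bromine–lithium exchange followed by borylation with a trialkyl borate and hydrolysis; at −78 °C the aryllithium should form faster than any attack on the chromene double bond or the allylic ether.

Step 11
Reactants: 15 7-(tert-butyldimethylsilyloxy)-6,8-bis(3-methylbut-2-en-1-yl)-4H-chromen-4-one; 19 (2,2-dimethyl-2H-chromen-6-yl)boronic acid
Product: 20 (2S)-7-(tert-butyldimethylsilyloxy)-2-(2,2-dimethyl-2H-chromen-6-yl)-6,8-bis(3-methylbut-2-en-1-yl)-2,3-dihydro-4H-chromen-4-one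
Conditions: [RhCl(C2H4)2]2 (1.5 mol%), (S)-MeO-F12-BIPHEP [(S)-6,6'-dimethoxy-2,2'-bis(bis(3,4,5-trifluorophenyl)phosphino)-1,1'-biphenyl] (3.3 mol%), 19 (2 equiv), KOH (20 mol%), toluene/H2O (10:1), 20 °C
Reagents that add atoms: none
Why: Rhodium-catalysed asymmetric 1,4-addition of an arylboronic acid to a chromone; transmetallation gives an aryl–rhodium species of monovalent rhodium bound to the (S)-bisphosphine, the C2=C3 bond inserts through the enone face selected by the ligand, and water protonates the rhodium enolate, which sets C2 as S. The electron-poor ligand speeds insertion into the weakly electrophilic chromone, and toluene at 20 °C holds back ring opening of the enolate and 1,2-addition to the product ketone. The trisubstituted prenyl alkenes and the hindered chromene alkene are not activated and should not insert.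

Step 12
Reactants: 20 (2S)-7-(tert-butyldimethylsilyloxy)-2-(2,2-dimethyl-2H-chromen-6-yl)-6,8-bis(3-methylbut-2-en-1-yl)-2,3-dihydro-4H-chromen-4-one
Product: 21 lespeflorin A3, (2S)-7-hydroxy-2-(2,2-dimethyl-2H-chromen-6-yl)-6,8-bis(3-methylbut-2-en-1-yl)-2,3-dihydro-4H-chromen-4-one
Conditions: TBAF (1.2 equiv), AcOH (1.2 equiv), THF, 0 °C
Reagents that add atoms: none
Why: Fluoride cleavage of an aryl silyl ether; acetic acid buffers the phenoxide so that retro-oxa-Michael opening of ring C, the only path to epimerisation at C2, is not triggered. The medium is never acidic enough to cyclise the prenyl groups onto the freed hydroxyl.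

## Compound list

1 | dimethyl 3-oxopentanedioate | COC(=O)CC(=O)CC(=O)OC | starting material
2 | 1-bromo-3-methylbut-2-ene | CC(C)=CCBr | starting material
3 | dimethyl 2-(3-methylbut-2-en-1-yl)-3-oxopentanedioate (not isolated) | COC(=O)C(CC=C(C)C)C(=O)CC(=O)OC | intermediate
4 | dimethyl 2,4-bis(3-methylbut-2-en-1-yl)-3-oxopentanedioate | COC(=O)C(CC=C(C)C)C(=O)C(CC=C(C)C)C(=O)OC | intermediate
5 | 2,10-dimethylundeca-2,9-dien-6-one | CC(C)=CCCC(=O)CCC=C(C)C | intermediate
6 | methyl acrylate | C=CC(=O)OC | starting material
7 | 2,4-bis(3-methylbut-2-en-1-yl)cyclohexane-1,3-dione | CC(C)=CCC1CCC(=O)C(CC=C(C)C)C1=O | intermediate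
8 | 1,3-bis(trimethylsilyloxy)-2,6-bis(3-methylbut-2-en-1-yl)cyclohexa-1,3-diene (major dienol ether, not isolated) | CC(C)=CCC1CC=C(O[Si](C)(C)C)C(CC=C(C)C)=C1O[Si](C)(C)C | intermediate
9 | 2,4-bis(3-methylbut-2-en-1-yl)-3-(trimethylsilyloxy)phenol (not isolated) | CC(C)=CCc1ccc(O)c(CC=C(C)C)c1O[Si](C)(C)C | intermediate
10 | 2,4-bis(3-methylbut-2-en-1-yl)benzene-1,3-diol | CC(C)=CCc1ccc(O)c(CC=C(C)C)c1O | intermediate
11 | 2,4-dihydroxy-3,5-bis(3-methylbut-2-en-1-yl)benzaldehyde | CC(C)=CCc1cc(C=O)c(O)c(CC=C(C)C)c1O | intermediate
12 | 4-(tert-butyldimethylsilyloxy)-2-hydroxy-3,5-bis(3-methylbut-2-en-1-yl)benzaldehyde | CC(C)=CCc1cc(C=O)c(O)c(CC=C(C)C)c1O[Si](C)(C)C(C)(C)C | intermediate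
13 | 1-[4-(tert-butyldimethylsilyloxy)-2-hydroxy-3,5-bis(3-methylbut-2-en-1-yl)phenyl]prop-2-yn-1-ol (racemic) | CC(C)=CCc1cc(C(O)C#C)c(O)c(CC=C(C)C)c1O[Si](C)(C)C(C)(C)C | intermediate
14 | 1-[4-(tert-butyldimethylsilyloxy)-2-hydroxy-3,5-bis(3-methylbut-2-en-1-yl)phenyl]prop-2-yn-1-one (not isolated) | CC(C)=CCc1cc(C(=O)C#C)c(O)c(CC=C(C)C)c1O[Si](C)(C)C(C)(C)C | intermediate
15 | 7-(tert-butyldimethylsilyloxy)-6,8-bis(3-methylbut-2-en-1-yl)-4H-chromen-4-one | CC(C)=CCc1cc2c(c(CC=C(C)C)c1O[Si](C)(C)C(C)(C)C)OC=CC2=O | intermediate
16 | 4-bromophenol | Oc1ccc(Br)cc1 | starting material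
17 | 3-methylbut-2-enal | CC(C)=CC=O | starting material
18 | 6-bromo-2,2-dimethyl-2H-chromene | CC1(C)C=Cc2cc(Br)ccc2O1 | intermediate
19 | (2,2-dimethyl-2H-chromen-6-yl)boronic acid | CC1(C)C=Cc2cc(B(O)O)ccc2O1 | intermediate
20 | (2S)-7-(tert-butyldimethylsilyloxy)-2-(2,2-dimethyl-2H-chromen-6-yl)-6,8-bis(3-methylbut-2-en-1-yl)-2,3-dihydro-4H-chromen-4-one | CC(C)=CCc1cc2c(c(CC=C(C)C)c1O[Si](C)(C)C(C)(C)C)O[C@H](c1ccc3c(c1)C=CC(C)(C)O3)CC2=O | intermediate
21 | lespeflorin A3, (2S)-7-hydroxy-2-(2,2-dimethyl-2H-chromen-6-yl)-6,8-bis(3-methylbut-2-en-1-yl)-2,3-dihydro-4H-chromen-4-one | CC(C)=CCc1cc2c(c(CC=C(C)C)c1O)O[C@H](c1ccc3c(c1)C=CC(C)(C)O3)CC2=O | target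

## Step count and least certain steps

Total step count: 12. Longest linear sequence: 10 (steps 1 to 8, 11 and 12); steps 9 and 10 form the two-step side branch to 19.

Step 3 (key step). The most likely failure is over-reaction of the open-chain adduct: a second Michael addition or anionic oligomerisation of 6, or consumption of 6 by the liberated methoxide, because the acyclic enolate is regenerated by proton transfer before it cyclises. Fallback, separating the two bond formations: setting out from 5, condensation with pyrrolidine (4 Å molecular sieves, toluene, reflux) gives the enamine 1-(2,10-dimethylundeca-2,5,9-trien-6-yl)pyrrolidine F1. Stork enamine addition of F1 to 6 (MeCN, reflux) and hydrolysis with aqueous AcOH/NaOAc gives the keto ester methyl 9-methyl-4-(3-methylbut-2-en-1-yl)-5-oxodec-8-enoate F2. A separate Claisen ring closure of F2 with KOtBu in THF then returns to the route at 7.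

Step 4. The likely failure is oxypalladation of a prenyl double bond by the newly formed phenol (Wacker-type ring closure), or incomplete enol silylation that leaves dione behind. Fallback without palladium: setting out from 7, the dianion formed with LiN(iPr)2 (2.2 equiv, THF, −78 to 0 °C) is sulfinylated at its CH2 terminus with methyl benzenesulfinate to give 2,4-bis(3-methylbut-2-en-1-yl)-6-(phenylsulfinyl)cyclohexane-1,3-dione F3. Thermal syn-elimination of F3 (toluene, 90 °C, CaCO3) and tautomerisation return to the route at 10.

Step 5. The likely failure is hydroxymethylation without the hydride-transfer step, followed by condensation of the benzylic alkoxide with a second arene (diarylmethane formation), because the resorcinol ring is very nucleophilic toward formaldehyde. Fallback by directed metalation: setting out from 10, protection with chloromethyl methyl ether and iPr2NEt gives 1,3-bis(methoxymethoxy)-2,4-bis(3-methylbut-2-en-1-yl)benzene F4. Ortho-lithiation of F4 (n-BuLi, TMEDA, THF, −78 to 0 °C) next to the less hindered acetal oxygen and quenching with DMF give 2,4-bis(methoxymethoxy)-3,5-bis(3-methylbut-2-en-1-yl)benzaldehyde F5. Brief treatment of F5 with catalytic HCl in MeOH at rt removes both acetals and returns to the route at 11.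

Step 11. The likely failures are insufficient enantioface discrimination, beta-alkoxide elimination of the rhodium enolate with opening of ring C, 1,2-addition of a second aryl group to the product ketone, and partial loss of the silyl group under aqueous hydroxide. Fallback by kinetic resolution: setting out from 15, addition of 19 with the achiral complex [Rh(OH)(cod)]2 in dioxane/H2O gives racemic 7-(tert-butyldimethylsilyloxy)-2-(2,2-dimethyl-2H-chromen-6-yl)-6,8-bis(3-methylbut-2-en-1-yl)-2,3-dihydro-4H-chromen-4-one F6. Asymmetric transfer hydrogenation of F6 with RuCl[(R,R)-TsDPEN](p-cymene) and HCO2H/Et3N should reduce the (2R) enantiomer preferentially to the cis-alcohol (2R,4R)-7-(tert-butyldimethylsilyloxy)-2-(2,2-dimethyl-2H-chromen-6-yl)-6,8-bis(3-methylbut-2-en-1-yl)chroman-4-ol F7, which is removed by chromatography. The unreduced (2S) ketone is 20, where the route is rejoined at the cost of half the material.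

Step 12. The likely failure is retro-oxa-Michael opening and reclosure of ring C while a phenoxide or a C3 enolate is present, which would erode the configuration at C2. Fallback that removes the ketone during deprotection: setting out from 20, NaBH4 (MeOH/THF, 0 °C) gives the alcohol (2S,4S)-7-(tert-butyldimethylsilyloxy)-2-(2,2-dimethyl-2H-chromen-6-yl)-6,8-bis(3-methylbut-2-en-1-yl)chroman-4-ol F8, which cannot open by beta-elimination. TBAF in THF then gives (2S,4S)-2-(2,2-dimethyl-2H-chromen-6-yl)-6,8-bis(3-methylbut-2-en-1-yl)chroman-4,7-diol F9, and MnO2 in CH2Cl2 reoxidises the benzylic alcohol of F9 under neutral conditions, rejoining the route at 21.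

## Further compounds

F1 | step 3 | 1-(2,10-dimethylundeca-2,5,9-trien-6-yl)pyrrolidine | CC(C)=CCC=C(CCC=C(C)C)N1CCCC1
F2 | step 3 | methyl 9-methyl-4-(3-methylbut-2-en-1-yl)-5-oxodec-8-enoate | COC(=O)CCC(CC=C(C)C)C(=O)CCC=C(C)C
F3 | step 4 | 2,4-bis(3-methylbut-2-en-1-yl)-6-(phenylsulfinyl)cyclohexane-1,3-dione | CC(C)=CCC1CC(S(=O)c2ccccc2)C(=O)C(CC=C(C)C)C1=O
F4 | step 5 | 1,3-bis(methoxymethoxy)-2,4-bis(3-methylbut-2-en-1-yl)benzene | CC(C)=CCc1ccc(OCOC)c(CC=C(C)C)c1OCOC
F5 | step 5 | 2,4-bis(methoxymethoxy)-3,5-bis(3-methylbut-2-en-1-yl)benzaldehyde | CC(C)=CCc1cc(C=O)c(OCOC)c(CC=C(C)C)c1OCOC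
F6 | step 11 | racemic 7-(tert-butyldimethylsilyloxy)-2-(2,2-dimethyl-2H-chromen-6-yl)-6,8-bis(3-methylbut-2-en-1-yl)-2,3-dihydro-4H-chromen-4-one | CC(C)=CCc1cc2c(c(CC=C(C)C)c1O[Si](C)(C)C(C)(C)C)OC(c1ccc3c(c1)C=CC(C)(C)O3)CC2=O
F7 | step 11 | (2R,4R)-7-(tert-butyldimethylsilyloxy)-2-(2,2-dimethyl-2H-chromen-6-yl)-6,8-bis(3-methylbut-2-en-1-yl)chroman-4-ol | CC(C)=CCc1cc2c(c(CC=C(C)C)c1O[Si](C)(C)C(C)(C)C)O[C@@H](c1ccc3c(c1)C=CC(C)(C)O3)C[C@H]2O
F8 | step 12 | (2S,4S)-7-(tert-butyldimethylsilyloxy)-2-(2,2-dimethyl-2H-chromen-6-yl)-6,8-bis(3-methylbut-2-en-1-yl)chroman-4-ol | CC(C)=CCc1cc2c(c(CC=C(C)C)c1O[Si](C)(C)C(C)(C)C)O[C@H](c1ccc3c(c1)C=CC(C)(C)O3)C[C@@H]2O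
F9 | step 12 | (2S,4S)-2-(2,2-dimethyl-2H-chromen-6-yl)-6,8-bis(3-methylbut-2-en-1-yl)chroman-4,7-diol | CC(C)=CCc1cc2c(c(CC=C(C)C)c1O)O[C@H](c1ccc3c(c1)C=CC(C)(C)O3)C[C@@H]2O
A1 | alternative 1 | (2E)-1-[2,4-dihydroxy-3,5-bis(3-methylbut-2-en-1-yl)phenyl]-3-(2,2-dimethyl-2H-chromen-6-yl)prop-2-en-1-one | CC(C)=CCc1cc(C(=O)/C=C/c2ccc3OC(C)(C)C=Cc3c2)c(O)c(CC=C(C)C)c1O
A2 | alternative 1 | 2-[(3E)-4-(2,2-dimethyl-2H-chromen-6-yl)-2-oxobut-3-en-1-yl]-3,5-bis(3-methylbut-2-en-1-yl)-4H-pyran-4-one | CC(C)=CCC1=COC(CC(=O)/C=C/c2ccc3OC(C)(C)C=Cc3c2)=C(CC=C(C)C)C1=O
A3 | alternative 2 | (2S,4S)-7-(tert-butyldimethylsilyloxy)-2-(2,2-dimethyl-2H-chromen-6-yl)-6,8-bis(3-methylbut-2-en-1-yl)chroman-4-ol | CC(C)=CCc1cc2c(c(CC=C(C)C)c1O[Si](C)(C)C(C)(C)C)O[C@H](c1ccc3c(c1)C=CC(C)(C)O3)C[C@@H]2O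
A4 | alternative 2 | (1S,3S)-1-[2-bromo-4-(tert-butyldimethylsilyloxy)-3,5-bis(3-methylbut-2-en-1-yl)phenyl]-3-(2,2-dimethyl-2H-chromen-6-yl)propane-1,3-diol | CC(C)=CCc1cc([C@@H](O)C[C@H](O)c2ccc3c(c2)C=CC(C)(C)O3)c(Br)c(CC=C(C)C)c1O[Si](C)(C)C(C)(C)C
A5 | alternative 3 | 2,6-bis(3-methylbut-2-en-1-yl)-3-(triisopropylsilyloxy)phenol | CC(C)=CCc1ccc(O[Si](C(C)C)(C(C)C)C(C)C)c(CC=C(C)C)c1O
A6 | alternative 3 | (3E)-1-diazo-7-methylocta-3,6-dien-2-one | CC(C)=CC/C=C/C(=O)C=[N+]=[N-]
A7 | alternative 3 | triisopropyl[(5-methylhex-4-en-1-yn-1-yl)oxy]silane | CC(C)=CCC#CO[Si](C(C)C)(C(C)C)C(C)C
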